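Late times come first here: at 30.0 min the south run reads 0 % of substrate, and from then on its target and other capture product move by about the scatter. So I look for the end state of the flask before any rate.

| setting | south | west | north | flask |
|---|---|---|---|---|
| substrate | 0.057 M | 0.057 M | 0.057 M | 0.057 M |
| first nucleophile | 0.55 equiv | 0.83 equiv | 1.1 equiv | 1.10 equiv |
| second nucleophile | 1.2 equiv | 1.2 equiv | 1.8 equiv | 1.20 equiv |
| remark | run made earlier | run made earlier | run made earlier |  |
| time |  |  |  | 3.0 h |

| run | time / min | target / % | other capture product / % | substrate / % |
|---|---|---|---|---|
| south | 8.00 | 6.1 | 65.0 | 14.4 |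
| south | 12.0 | 5.8 | 72.0 | 5.8 |
| south | 20.0 | 8.0 | 74.4 | 2.8 |
| south | 30.0 | 5.8 | 76.3 | 0 |
| south | 50.0 | 5.1 | 77.8 | 0 |
| south | 80.0 | 6.6 | 76.6 | 1.1 |
| south | 120 | 6.4 | 75.3 | 0 |
| west | 8.00 | 8.3 | 60.5 | 12.0 |
| west | 12.0 | 6.1 | 65.4 | 4.9 |
| west | 20.0 | 6.4 | 68.7 | 0.8 |
| west | 30.0 | 7.8 | 69.3 | 1.0 |
| west | 50.0 | 7.2 | 67.1 | 0 |
| west | 80.0 | 7.3 | 69.2 | 0 |
| west | 120 | 6.8 | 69.0 | 0 |
| north | 8.00 | 5.6 | 69.8 | 5.4 |
| north | 15.0 | 7.3 | 72.6 | 0 |
| north | 30.0 | 6.7 | 71.8 | 0.3 |
| north | 60.0 | 7.7 | 72.9 | 0.4 |
| north | 120 | 4.7 | 74.2 | 0.4 |

(standard deviation of a reading: 1 percentage point)

- in percentages every species weighs as the substrate in it: one side product counts as two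
- reactions considered so far: substrate <-> intermediate; first nucleophile + intermediate -> target; second nucleophile + intermediate -> other capture product; substrate + target -> side product; target <-> isomer of the product

- ratio of target to other capture product at 5.0 s
- ratio of target to other capture product at 4.0 min
- ratio of target to other capture product at 3.0 h
- which of target and other capture product there is more of at 3.0 h

Which given numbers must be known well? The latest time need not be, as far as the runs show: the south target reading changes by 0.6 percentage points between 30.0 min and 120 min, which is inside the scatter, though that run stops before 3.0 h. The substrate concentration is 0.057 M in the flask and in the south, west and north runs, so it needs no correction and the runs cannot test it. An error in either nucleophile charge passes into the answer in proportion, if the end ratio follows the charge ratio, and the runs below can test that no more closely than their scatter allows. The late target level is the delicate number: a scatter of 1 point is 13.9 % of the west target reading at 50.0 min, a larger error than the 1.49 % on the other capture product beside it. So I pool the readings from 30.0 min on.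

For each run I divide summed target by summed other capture product, then by the charge ratio of first to second nucleophile. This gives 0.170 for south, 0.153 for west and 0.143 for north. Their mean, 0.155, is the end factor: the late ratio of target to other capture product per unit of charge ratio, an apparent selectivity factor read at this substrate concentration.

The flask has a charge ratio of 0.917, so I commit to an end ratio of 0.143, with target less than other capture product. The end factor says nothing about 5.0 s or 4.0 min.

For the ratios at 5.0 s, 4.0 min and 3.0 h the forecast gives 0.4, 0.18 and 0.14, with other capture product ahead, and says of the drain on target “the data can't tell these apart”.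

At those times the flask gives 0.440, 0.176 and 0.143, and at 3.0 h it holds 9.03 % target against 63.1 % other capture product.

    substrate ⇌ intermediate (K = 0.00250, k = 0.760 /min)
    first nucleophile + intermediate → target (k = 1300 /M/min)
    second nucleophile + intermediate → other capture product (k = 2600 /M/min)
    substrate + target → side product (k = 2.10 /M/min)
    target ⇌ isomer of the product (K = 2.50, k = 0.970 /min)

Divided by its charge ratio, the end ratio of the flask is 0.156, against the end factor of 0.155 from the earlier runs. A neighbouring flask keeps the recipe but has 0.720 equiv of second nucleophile. Its charge ratio is 1.53, so the end factor gives an end ratio of 0.238. At 3.0 h that neighbour stands at 0.251, with 12.2 % target and 48.4 % other capture product.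

The readings stem from a simulated flask from invented constants, noise included.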